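**Assumption:** The target SMILES corresponds to (2S,3S)-2,3-bis(4-hydroxy-3-methoxybenzyl)butane-1,2,4-triol. I number the chain C1 (CH2OH), C2 (the quaternary carbinol), C3 (the CH) and C4 (CH2OH). The target is acyclic, so no ring is built except the transient epoxide.

## Retrosynthetic overview
1. Carinol comes from global O-debenzylation of the tri-O-benzyl triol **15**.
2. The C3–CH2Ar bond and the C3 stereocentre come from regiospecific SN2 opening, at the secondary carbon, of the trisubstituted 2,3-epoxy alcohol **12** with ArCH2MgCl/Cu.
3. **12** comes from Sharpless asymmetric epoxidation of the (E)-2-benzyl allylic alcohol **10**. This sets C2, and the alkene geometry fixes the relative configuration at C3.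
4. **10** comes from DIBAL reduction of the (E)-enoate **9**, which is made by Horner–Wadsworth–Emmons olefination of the α-benzyl phosphonate **7** with BnOCH2CHO (**8**).
5. **7** is made by alkylating triethyl phosphonoacetate with the vanillyl-derived benzylic chloride **5**. The same chloride gives the Grignard reagent for the opening step.

## Route

**Step 1**
Reactants: 1 (vanillyl alcohol); 2 (benzyl bromide)
Product: 3 (4-benzyloxy-3-methoxybenzyl alcohol)
Conditions: K2CO3, DMF, 60 °C
Reagents that add atoms: benzyl bromide, BrCc1ccccc1
Why: K2CO3 deprotonates only the phenol (pKa about 10), so this is a chemoselective Williamson O-benzylation. The benzylic alcohol is untouched.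

**Step 2**
Reactants: 3; 4 (thionyl chloride)
Product: 5 (4-benzyloxy-3-methoxybenzyl chloride)
Conditions: SOCl2, CH2Cl2, 0 °C, 1 h. Concentrate and use at once.
Reagents that add atoms: thionyl chloride, O=S(Cl)Cl
Why: This is a standard alcohol-to-chloride conversion. The electron-rich benzylic chloride is unstable, so it is used crude and immediately.

**Step 3**
Reactants: 6 (triethyl phosphonoacetate); 5
Product: 7 (ethyl 3-[4-(benzyloxy)-3-methoxyphenyl]-2-(diethoxyphosphoryl)propanoate)
Conditions: NaH, THF, 0 °C to rt (6 in 1.5-fold excess)
Reagents that add atoms: none (NaH only deprotonates)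
Why: The stabilised phosphonate carbanion undergoes SN2 alkylation with the benzylic chloride. Excess phosphonate suppresses dialkylation.

**Step 4**
Reactants: 7; 8 (benzyloxyacetaldehyde)
Product: 9 ((E)-ethyl 4-benzyloxy-2-[4-(benzyloxy)-3-methoxybenzyl]but-2-enoate)
Conditions: LiCl, DBU, MeCN, 0 °C to rt
Reagents that add atoms: none
Why: Masamune–Roush Horner–Wadsworth–Emmons olefination of an α-branched phosphonate gives the E-trisubstituted enoate, with the ester trans to CH2OBn. This geometry is what later fixes the C2/C3 relative configuration, and any Z isomer is removed by chromatography.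

**Step 5**
Reactants: 9
Product: 10 ((E)-4-benzyloxy-2-[4-(benzyloxy)-3-methoxybenzyl]but-2-en-1-ol)
Conditions: DIBAL-H (2.5 equiv), CH2Cl2, −78 °C to 0 °C
Reagents that add atoms: none (DIBAL-H adds only hydrogen)
Why: 1,2-reduction of the ester gives the allylic alcohol. The benzyl ethers and the alkene geometry are unaffected.

**Step 6**
Reactants: 10; 11 (tert-butyl hydroperoxide)
Product: 12 ((2R,3R)-epoxy alcohol: {(2R,3R)-2-[4-(benzyloxy)-3-methoxybenzyl]-3-(benzyloxymethyl)oxiran-2-yl}methanol)
Conditions: Ti(OiPr)4 (10 mol%), D-(−)-DET (12 mol%), TBHP, 4 Å MS, CH2Cl2, −20 °C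
Reagents that add atoms: TBHP, CC(C)(C)OO (supplies the epoxide oxygen)
Why: Sharpless asymmetric epoxidation of a 2-substituted (E)-allylic alcohol with D-(−)-DET delivers oxygen to one face and sets C2 as R. The trans geometry gives the (2R,3R) epoxide, whose C3 inverts in step 8 to the required relative configuration.

**Step 7**
Reactants: 5; 13 (magnesium)
Product: 14 (4-benzyloxy-3-methoxybenzylmagnesium chloride)
Conditions: Mg turnings, I2 (cat.), THF, 0 °C, 1 h. Use at once.
Reagents that add atoms: magnesium, [Mg]
Why: Ordinary Grignard formation. Slow addition of 5 at low temperature keeps Wurtz homocoupling down.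

**Step 8**
Reactants: 12; 14 (4 equiv)
Product: 15 (tri-O-benzyl carinol)
Conditions: CuI (20 mol%), THF, −40 °C to 0 °C; NH4Cl work-up
Reagents that add atoms: none beyond 14 (CuI is catalytic)
Why: Cu-catalysed Grignard opening of a 2,3-epoxy alcohol occurs at the unhindered secondary C3 by SN2, with inversion. This creates the C3 stereocentre (S) and releases the tertiary C2 alkoxide with its configuration untouched. The quaternary C2 is not attacked, and the magnesium alkoxide of the free CH2OH helps direct the reaction.

**Step 9**
Reactants: 15
Product: 16 ((−)-carinol)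
Conditions: H2 (1 atm), 10% Pd/C, EtOAc/EtOH, rt
Reagents that add atoms: none (H2 adds only hydrogen)
Why: Hydrogenolysis removes the two aryl O-benzyl groups and the primary O-benzyl group. The tertiary alcohol, the aryl methyl ethers and both stereocentres are unaffected, since neither is benzylic or α to a carbonyl.

## Compound list
| No. | Name | SMILES | Role |
|---|---|---|---|
| 1 | vanillyl alcohol | OCc1ccc(O)c(OC)c1 | starting material |
| 2 | benzyl bromide | BrCc1ccccc1 | starting material |
| 3 | 4-benzyloxy-3-methoxybenzyl alcohol | COc1cc(CO)ccc1OCc1ccccc1 | intermediate |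
| 4 | thionyl chloride | O=S(Cl)Cl | starting material |
| 5 | 4-benzyloxy-3-methoxybenzyl chloride | COc1cc(CCl)ccc1OCc1ccccc1 | intermediate |
| 6 | triethyl phosphonoacetate | CCOC(=O)CP(=O)(OCC)OCC | starting material |
| 7 | α-(arylmethyl) phosphonoester | CCOC(=O)C(Cc1ccc(OCc2ccccc2)c(OC)c1)P(=O)(OCC)OCC | intermediate |
| 8 | benzyloxyacetaldehyde | O=CCOCc1ccccc1 | starting material |
| 9 | (E)-enoate | CCOC(=O)/C(Cc1ccc(OCc2ccccc2)c(OC)c1)=C/COCc1ccccc1 | intermediate |
| 10 | (E)-allylic alcohol | OC/C(Cc1ccc(OCc2ccccc2)c(OC)c1)=C/COCc1ccccc1 | intermediate |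
| 11 | tert-butyl hydroperoxide | CC(C)(C)OO | starting material |
| 12 | (2R,3R)-epoxy alcohol | OC[C@@]1(Cc2ccc(OCc3ccccc3)c(OC)c2)O[C@@H]1COCc1ccccc1 | intermediate |
| 13 | magnesium | [Mg] | starting material |
| 14 | 4-benzyloxy-3-methoxybenzylmagnesium chloride | COc1cc(C[Mg]Cl)ccc1OCc1ccccc1 | intermediate |
| 15 | tri-O-benzyl carinol | COc1cc(C[C@@H](COCc2ccccc2)[C@](O)(CO)Cc2ccc(OCc3ccccc3)c(OC)c2)ccc1OCc1ccccc1 | intermediate |
| 16 | (−)-carinol | COc1cc(C[C@@H](CO)[C@](O)(CO)Cc2ccc(O)c(OC)c2)ccc1O | target |

## Totals
Total steps: 9. Longest linear sequence: 8 (steps 1, 2, 3, 4, 5, 6, 8, 9). Step 7 is a side branch.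

## Three steps most likely to fail
1. **Step 8 (Cu-catalysed benzyl Grignard opening).** Possible problems are attack at the tertiary C2, Payne rearrangement, chlorohydrin formation from MgCl2, and Wurtz by-products.
   *Fallback (different approach):* abandon the epoxide. Build the lactone route instead: enantioenriched 4-(ArCH2)-3-silyloxy-γ-butyrolactone, enolate benzylation anti to the C4 benzyl (which puts the new benzyl trans to it, as the target requires), then LiAlH4 and hydrogenolysis.
2. **Step 6 (Sharpless asymmetric epoxidation of the hindered 2-arylmethyl trisubstituted alkene).** It may be sluggish or give modest ee.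
   *Fallback (different approach):* make the racemic epoxy alcohol with VO(acac)2/TBHP, then do a Sharpless kinetic resolution or a lipase-mediated resolution, so the stereochemistry comes from resolution rather than asymmetric induction.
3. **Step 4 (Horner–Wadsworth–Emmons olefination).** The aldehyde is enolisable and prone to polymerisation, and E/Z selectivity may be poor.
   *Fallback (different approach):* prepare the (Z)-α-bromo enoate by Wittig olefination with Ph3P=C(Br)CO2Et, then install the arylmethyl group by Negishi coupling with ArCH2ZnCl, which gives the trisubstituted alkene by cross-coupling instead of olefination.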